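**Plan**
1. Atoms keep their gibberellane numbers throughout (C7, C19, C20 are the carboxyl carbons, C18 the C4 methyl, C17 the exocyclic CH2); β is the face of rings A/B/C that carries H5 and H9.
2. Retrosynthesis cuts, in this order: the two ester methyls, C16=C17, the C2–O and C3–O bonds, C8–C15 (ring D), the C16 oxygen (from a C13 vinyl group), C6=C8 (ring B), C13–C16, C5–C6 with C4–C18, C10–C1 with C4=C5 (ring A), C10–C5, O–C20 (lactone) and C9–C10.
3. Forward: ring C comes from a quinone monoketal, the δ-lactone is closed onto it, ring A is spiro-annulated at C10, ring B is closed by olefination and ring D by enolate conjugate addition; dihydroxylation, methylenation and ester cleavage finish the synthesis.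
4. Enabling feature: C8 is quaternary, β to the C7 carboxyl through C6 and 1,3 to C13 across ring C, so an acetyl group (C16, C15) held axial on C13 by the C20→C12 lactone can add through C15 to a C6=C8 enoate and close ring D.
5. Stereochemistry: C9 by catalytic asymmetric Michael addition; C12 by cis-selective reduction (only the cis alcohol lactonises); C10, C5, C4 and C13 by attack anti to the ketal, the bridgehead, the axial lactone carbonyl and the lactone bridge; C8 by the tether; C6 by equilibration; C2/C3 by β-face osmylation.

Key step: step 15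

Assumption: the (S)-binaphthoxide catalyst of step 1 is written on the expectation that its sense of induction on 2-cyclohexenone carries over to the dienone (if not, its antipode is used), and methyl 5-methoxy-3-oxopentanoate is taken to be a catalogue chemical.

**Route**

Step 1
Reactants: 1 4,4-dimethoxycyclohexa-2,5-dien-1-one; 2 dimethyl malonate
Product: 3 dimethyl 2-[(1S)-6,6-dimethoxy-3-oxocyclohex-4-en-1-yl]propanedioate
Conditions: LiAl[(S)-binaphthoxide]2 (10 mol%), KOtBu (9 mol%), 4 Å MS, THF, 25 °C; 1 in excess (1.5 equiv)
Reagents that add atoms: none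
Why: Catalytic asymmetric Michael addition of a malonate to a cyclic enone under heterobimetallic Lewis acid/Brønsted base catalysis: the two β-carbons of the dienone are equivalent, the catalyst selects the enantiotopic face that makes C9 (S), and the monoadduct, flanked by the ketal, should be a poorer acceptor than 1.

Step 2
Reactants: 3 dimethyl 2-[(1S)-6,6-dimethoxy-3-oxocyclohex-4-en-1-yl]propanedioate
Product: 4 methyl 2-[(1S)-6,6-dimethoxy-3-oxocyclohex-4-en-1-yl]acetate
Conditions: LiCl, H2O (2 equiv), DMSO, 130 °C
Reagents that add atoms: none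
Why: Krapcho dealkoxycarbonylation removes one malonate ester under near-neutral conditions, under which the ketal, the enone and the non-enolisable C9 centre should be preserved.

Step 3
Reactants: 4 methyl 2-[(1S)-6,6-dimethoxy-3-oxocyclohex-4-en-1-yl]acetate
Product: 5 methyl 2-[(1S,3S)-3-hydroxy-6,6-dimethoxycyclohex-4-en-1-yl]acetate (cis)
Conditions: NaBH4, CeCl3·7H2O, MeOH, −78 to 0 °C; NaHCO3 work-up
Reagents that add atoms: none
Why: Luche 1,2-reduction of the enone, in which axial hydride attack on the 5-substituted cyclohexenone half-chair (as in the reduction of carvone to cis-carveol) gives the cis allylic alcohol and so sets C12 with its oxygen on the same face as the C9 side chain.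

Step 4
Reactants: 5 methyl 2-[(1S,3S)-3-hydroxy-6,6-dimethoxycyclohex-4-en-1-yl]acetate
Product: 6 (1S,5S)-6,6-dimethoxy-2-oxabicyclo[3.3.1]non-7-en-3-one (ring C with the C20→C12 lactone; C8 as dimethyl ketal, C13=C14)
Conditions: KOtBu (10 mol%), THF (0.02 M), 0 to 25 °C
Reagents that add atoms: none
Why: Base-catalysed intramolecular transesterification in dilute aprotic solution closes the bridged δ-lactone from the cis hydroxy ester only, since it alone can place both groups 1,3-diaxial, so that any trans alcohol from step 3 is left uncyclised and removed.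

Step 5
Reactants: 6 (1S,5S)-6,6-dimethoxy-2-oxabicyclo[3.3.1]non-7-en-3-one
Product: 7 (1S,5S)-4-formyl-6,6-dimethoxy-2-oxabicyclo[3.3.1]non-7-en-3-one (C10 formylated; present mainly as the hydroxymethylene enol)
Conditions: NaH, HCO2Et, THF, 0 to 25 °C; then AcOH, 0 °C
Reagents that add atoms: ethyl formate, CCOC=O
Why: Crossed Claisen condensation of the lactone enolate, the only enolisable position, with ethyl formate introduces C5 at C10 and turns C10 into a soft 1,3-dicarbonyl carbon acid.

Step 6
Reactants: 8 methyl 5-methoxy-3-oxopentanoate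
Product: 9 methyl 3-oxopent-4-enoate (Nazarov reagent)
Conditions: TsOH·H2O (2 mol%), 110 °C, 20 mbar, distillation into a cold receiver; used at once
Reagents that add atoms: none
Why: Acid-catalysed β-elimination of methanol from the β-methoxy ketone, with the volatile vinyl ketone distilled out as it forms, gives the Nazarov reagent for immediate use.

Step 7
Reactants: 7 (1S,5S)-4-formyl-6,6-dimethoxy-2-oxabicyclo[3.3.1]non-7-en-3-one; 9 methyl 3-oxopent-4-enoate
Product: 11 spiro keto ester (ring A as methyl cyclohex-2-enone-2-carboxylate: C3 ketone, C4=C5, C19 ester on C4; spiro at C10 to the ketal lactone; C1 anti to C8), via Michael adduct 10 (not isolated)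
Conditions: Cs2CO3 (0.3 equiv), CH2Cl2, 0 to 25 °C, 9 added slowly
Reagents that add atoms: none
Why: Robinson-type annulation with the Nazarov reagent: Michael addition of the formyl lactone anion to the vinyl ketone on the face of C10 anti to the bulky ketal carbon C8 on the neighbouring bridgehead sets the spiro centre C10 (C1 anti to C8), and intramolecular Knoevenagel condensation of the β-keto ester methylene C4 with the aldehyde C5 closes ring A as the alkylidene β-keto ester.

Step 8
Reactants: 11 spiro keto ester; 12 trimethyl phosphonoacetate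
Product: 14 ring-A keto diester phosphonate (C3 ketone; C4 with β-methyl and α-CO2Me; C5 with H5 β carrying CH(CO2Me)P(O)(OMe)2 as both C6 epimers; ketal lactone unchanged), via sodium enolate 13 (not isolated)
Conditions: NaH (1.0 equiv), THF, 0 to 25 °C; then MeI, 25 to 40 °C
Reagents that add atoms: iodomethane, CI
Why: Michael addition of the phosphonoacetate anion to the doubly activated alkene on the face of C5 anti to the bridgehead C9 sets C5 (H5 β) and leaves a β-keto ester enolate that is C-methylated in the same flask (enolate alkylation) from the β face, away from the axial lactone carbonyl C20, so that the C4 ester ends axial and cis to C20; C6 forms as an epimer mixture that is erased in step 11.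

Step 9
Reactants: 14 ring-A keto diester phosphonate
Product: 15 γ-acyloxy enone (14 with the ketal replaced by the C8 ketone, conjugated to C13=C14)
Conditions: 1 M aq. HCl, THF, 0 to 25 °C
Reagents that add atoms: water, O
Why: Acid-catalysed ketal hydrolysis unmasks the C8 ketone as a γ-acyloxy enone, which should be stable because its only α-hydrogen sits on the bridgehead C9 and cannot enolise toward loss of the lactone oxygen.

Step 10
Reactants: 15 γ-acyloxy enone; 16 potassium vinyltrifluoroborate
Product: 17 13β-vinyl C8 ketone (vinyl axial, trans to the C12 oxygen)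
Conditions: [Rh(cod)Cl]2 (3 mol%), dioxane/H2O (10:1), 80 °C
Reagents that add atoms: none
Why: [Rh(cod)Cl]2-catalysed conjugate addition of the vinylboron reagent (Hayashi–Miyaura reaction) delivers the vinyl group to C13 on the β face, anti to the C12 oxygen and to the lactone bridge that covers the α face, and gives an oxygen-bound rhodium enolate that is simply protonated, so that no carbon–metal bond is formed next to the acyloxy group.

Step 11
Reactants: 17 13β-vinyl C8 ketone
Product: 18 tricyclic lactone keto enoate (rings A, B, C; C3 ketone; C6=C8 enoate; 13β-vinyl)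
Conditions: NaH (1.05 equiv), THF, 0 to 50 °C
Reagents that add atoms: none
Why: Intramolecular Horner–Wadsworth–Emmons olefination: the C6 phosphonate carbanion, the most acidic site, adds to the C8 ketone and loss of dimethyl phosphate gives the tetrasubstituted C6=C8 enoate, closing ring B trans-fused to ring A because C6 and C9 are both equatorial on ring A.

Step 12
Reactants: 18 tricyclic lactone keto enoate
Product: 19 C2=C3 enol triflate of 18 (C3–OTf)
Conditions: KN(SiMe3)2, THF, −78 °C; PhNTf2, −78 to 0 °C
Reagents that add atoms: N-phenylbis(trifluoromethanesulfonimide), O=S(=O)(N(c1ccccc1)S(=O)(=O)C(F)(F)F)C(F)(F)F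
Why: The C3 ketone can enolise only toward C2 because C4 is quaternary, and O-sulfonylation of the kinetic potassium enolate with PhNTf2 gives the C2=C3 enol triflate.

Step 13
Reactants: 19 C2=C3 enol triflate
Product: 20 tricyclic lactone diene ester (C2=C3 alkene, C6=C8 enoate, 13β-vinyl)
Conditions: Pd(OAc)2 (5 mol%), PPh3 (10 mol%), HCO2H, Bu3N, DMF, 60 °C
Reagents that add atoms: none
Why: Pd(OAc)2/PPh3-catalysed formate reduction of the enol triflate gives the C2=C3 alkene, and it is placed after step 10 so that the lactone is no longer allylic and cannot ionise on zerovalent palladium.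

Step 14
Reactants: 20 tricyclic lactone diene ester
Product: 21 tricyclic lactone enoate with axial 13β-acetyl group (key-step precursor)
Conditions: PdCl2 (10 mol%), CuCl (1 equiv), O2 (1 atm), DMF/H2O (7:1), 25 °C
Reagents that add atoms: water, O
Why: Tsuji–Wacker oxidation converts the terminal vinyl group with Markovnikov selectivity into the methyl ketone under non-basic conditions, the 1,2-disubstituted ring-A alkene and the tetrasubstituted enoate being much slower substrates.

Step 15
Reactants: 21 tricyclic lactone enoate with axial 13β-acetyl group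
Product: 24 tetracyclic C16 ketone dimethyl ester (ring D closed; C2=C3; H6 α), via lithium ketone enolate 22 (not isolated), via lithium ester enolate 23 (not isolated)
Conditions: LiN(SiMe3)2 (1.5 equiv), THF, −78 to 0 °C; then tBuOH, KOtBu (0.2 equiv), 25 °C; AcOH
Reagents that add atoms: none
Why: LiN(SiMe3)2 removes a methyl proton of the acetyl group under kinetic control and, on warming, the lithium enolate adds through C15 to C8 of the β,β-disubstituted enoate, an intramolecular Michael addition of a ketone enolate of the type known to close bicyclo[3.2.1]octanones. Ring D (C8, C14, C13, C16, C15) closes in a 5-exo-trig mode with respect to the acceptor, the enolate double bond lying inside the new ring as in cyclopentanone-forming aldol closures. The lactone locks ring C in the chair in which the acetyl group is axial and 1,3 to C8, so C15 can reach C8 only from the β face and the quaternary centre is set by this tether geometry. C6 is set afterwards by protonation of the ester enolate and equilibration with catalytic KOtBu in tert-butanol to the more stable isomer with H6 trans to H5. The selectivity needed is enolisation at the methyl group and not at C13, whose enolate would expel the C12 carboxylate; it is secured by the kinetic amide base at −78 °C, and alkoxide is admitted only after cyclisation, when C13 is a bridgehead that cannot enolise.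

Step 16
Reactants: 24 tetracyclic C16 ketone dimethyl ester
Product: 25 2β,3β-dihydroxy C16 ketone dimethyl ester
Conditions: OsO4 (2 mol%), NMO, acetone/H2O (5:1), 25 °C
Reagents that add atoms: N-methylmorpholine N-oxide, C[N+]1([O-])CCOCC1; water, O
Why: Upjohn dihydroxylation: OsO4 adds to the only remaining alkene from the β face, opposite the axial C19 ester on C4 and the axial lactone carbonyl on C10, to give the cis 2β,3β-diol.

Step 17
Reactants: 25 2β,3β-dihydroxy C16 ketone dimethyl ester
Product: 26 2β,3β-dihydroxy 16-methylene dimethyl ester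
Conditions: Zn, CH2Br2, TiCl4, THF, 0 to 5 °C (reagent aged, used in excess); then 25 in CH2Cl2, 25 °C
Reagents that add atoms: dibromomethane, BrCBr
Why: Takai–Lombardo methylenation with the non-basic Zn/CH2Br2/TiCl4 reagent converts the bridged ketone into the exocyclic alkene while esters and the lactone are inert, C6 cannot epimerise and the free hydroxyl groups only consume excess reagent.

Step 18
Reactants: 26 2β,3β-dihydroxy 16-methylene dimethyl ester
Product: 27 target CNP0212122.1 (2β,3β-dihydroxy-16-methylene 7,19-diacid, C20→C12 lactone)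
Conditions: LiSCH2CH2CH3 (excess), HMPA, 25 °C; then 1 M HCl to pH 3
Reagents that add atoms: none
Why: Thiolate demethylation (SN2 at the methyl carbons) frees the two hindered carboxylic acids without hydroxide, so the lactone is kept and the 3-hydroxy group, which is β to the C19 carbonyl, is not exposed to retro-aldol conditions.

**Compound list**

1 | 4,4-dimethoxycyclohexa-2,5-dien-1-one | COC1(OC)C=CC(=O)C=C1 | starting material
2 | dimethyl malonate | COC(=O)CC(=O)OC | starting material
3 | dimethyl 2-[(1S)-6,6-dimethoxy-3-oxocyclohex-4-en-1-yl]propanedioate | COC(=O)C(C(=O)OC)[C@@H]1CC(=O)C=CC1(OC)OC | intermediate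
4 | methyl 2-[(1S)-6,6-dimethoxy-3-oxocyclohex-4-en-1-yl]acetate | COC(=O)C[C@@H]1CC(=O)C=CC1(OC)OC | intermediate
5 | methyl 2-[(1S,3S)-3-hydroxy-6,6-dimethoxycyclohex-4-en-1-yl]acetate (cis) | COC(=O)C[C@@H]1C[C@H](O)C=CC1(OC)OC | intermediate
6 | (1S,5S)-6,6-dimethoxy-2-oxabicyclo[3.3.1]non-7-en-3-one | O=C1C[C@@H]2C[C@H](O1)C=CC2(OC)OC | intermediate
7 | (1S,5S)-4-formyl-6,6-dimethoxy-2-oxabicyclo[3.3.1]non-7-en-3-one (drawn as the aldehyde tautomer, C10 enolised) | O=CC1[C@@H]2C[C@H](OC1=O)C=CC2(OC)OC | intermediate
8 | methyl 5-methoxy-3-oxopentanoate | COCCC(=O)CC(=O)OC | starting material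
9 | methyl 3-oxopent-4-enoate (Nazarov reagent) | C=CC(=O)CC(=O)OC | intermediate
10 | Michael adduct: 7 carrying the methyl 3-oxopentanoate chain on C10, anti to C8 | O=C[C@@]1(CCC(=O)CC(=O)OC)[C@@H]2C[C@H](OC1=O)C=CC2(OC)OC | intermediate
11 | spiro keto ester (ring A enone ester spiro at C10 to the ketal lactone) | COC(=O)C1=C[C@@]2(CCC1=O)[C@@H]3C[C@H](OC2=O)C=CC3(OC)OC | intermediate
12 | trimethyl phosphonoacetate | COC(=O)CP(=O)(OC)OC | starting material
13 | sodium enolate (C3–ONa, C3=C4) of the phosphonoacetate Michael adduct | COC(=O)C(P(=O)(OC)OC)[C@@H]1C(C(=O)OC)=C(O[Na])CC[C@@]12[C@@H]3C[C@H](OC2=O)C=CC3(OC)OC | intermediate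
14 | ring-A keto diester phosphonate (C4 β-Me, α-CO2Me; H5 β; C6 both epimers) | COC(=O)C(P(=O)(OC)OC)[C@@H]1[C@](C)(C(=O)OC)C(=O)CC[C@@]12[C@@H]3C[C@H](OC2=O)C=CC3(OC)OC | intermediate
15 | γ-acyloxy enone (C8 ketone, C13=C14) | COC(=O)C(P(=O)(OC)OC)[C@@H]1[C@](C)(C(=O)OC)C(=O)CC[C@@]12[C@@H]3C[C@H](OC2=O)C=CC3=O | intermediate
16 | potassium vinyltrifluoroborate | [K+].C=C[B-](F)(F)F | starting material
17 | 13β-vinyl C8 ketone | COC(=O)C(P(=O)(OC)OC)[C@@H]1[C@](C)(C(=O)OC)C(=O)CC[C@@]12[C@@H]3C[C@H](OC2=O)[C@@H](C=C)CC3=O | intermediate
18 | tricyclic lactone keto enoate (C3 ketone, C6=C8, 13β-vinyl) | C=C[C@H]1CC2=C(C(=O)OC)[C@H]3[C@](CCC(=O)[C@@]3(C)C(=O)OC)(C(=O)O[C@H]1C4)[C@@H]24 | intermediate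
19 | C2=C3 enol triflate of 18 | C=C[C@H]1CC2=C(C(=O)OC)[C@H]3[C@](CC=C(OS(=O)(=O)C(F)(F)F)[C@@]3(C)C(=O)OC)(C(=O)O[C@H]1C4)[C@@H]24 | intermediate
20 | tricyclic lactone diene ester (C2=C3, C6=C8, 13β-vinyl) | C=C[C@H]1CC2=C(C(=O)OC)[C@H]3[C@](CC=C[C@@]3(C)C(=O)OC)(C(=O)O[C@H]1C4)[C@@H]24 | intermediate
21 | tricyclic lactone enoate with axial 13β-acetyl group (key-step precursor) | CC(=O)[C@H]1CC2=C(C(=O)OC)[C@H]3[C@](CC=C[C@@]3(C)C(=O)OC)(C(=O)O[C@H]1C4)[C@@H]24 | intermediate
22 | lithium enolate of 21 on the methyl side (C15=C16–OLi) | C=C(O[Li])[C@H]1CC2=C(C(=O)OC)[C@H]3[C@](CC=C[C@@]3(C)C(=O)OC)(C(=O)O[C@H]1C4)[C@@H]24 | intermediate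
23 | lithium ester enolate of the tetracycle (C6=C7(OMe)OLi) | O=C1C[C@]23C[C@H]1[C@@H]1C[C@H]2[C@@]2(CC=C[C@@](C)(C(=O)OC)[C@H]2C3=C(OC)O[Li])C(=O)O1 | intermediate
24 | tetracyclic C16 ketone dimethyl ester (key-step product) | O=C1C[C@]23C[C@H]1[C@@H]1C[C@H]2[C@@]2(CC=C[C@@](C)(C(=O)OC)[C@H]2[C@@H]3C(=O)OC)C(=O)O1 | intermediate
25 | 2β,3β-dihydroxy C16 ketone dimethyl ester | O=C1C[C@]23C[C@H]1[C@@H]1C[C@H]2[C@@]2(C[C@H](O)[C@H](O)[C@@](C)(C(=O)OC)[C@H]2[C@@H]3C(=O)OC)C(=O)O1 | intermediate
26 | 2β,3β-dihydroxy 16-methylene dimethyl ester | C=C1C[C@]23C[C@H]1[C@@H]1C[C@H]2[C@@]2(C[C@H](O)[C@H](O)[C@@](C)(C(=O)OC)[C@H]2[C@@H]3C(=O)OC)C(=O)O1 | intermediate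
27 | CNP0212122.1 | C=C1C[C@]23C[C@H]1[C@@H]1C[C@H]2[C@@]2(C[C@H](O)[C@H](O)[C@@](C)(C(=O)O)[C@H]2[C@@H]3C(=O)O)C(=O)O1 | target

**Step count and risks**

Total: 18 steps. Longest linear sequence: 17 steps (steps 1–5 and 7–18); step 6 prepares the annulation reagent on a side branch.

Steps most likely to fail: 15, 1 and 7.

Step 15. During enolisation or the slow addition to the tetrasubstituted acceptor, the lithium enolate may exchange protons with ketone that is not yet deprotonated. The C13 enolate formed in this way expels the C12 carboxylate and the lactone opens. The fallback sets out from 21 and comes back at 24. LiN(SiMe3)2 is added at −78 °C to a THF solution of 21 that already contains Me3SiCl, so that the methyl-side enolate is silylated as it forms and gives the trimethylsilyl enol ether F1. TiCl4 in CH2Cl2 at −78 °C then activates the enoate for an intramolecular Mukaiyama–Michael addition, in which no free ketone enolate is present. After aqueous work-up the C6 epimers are equilibrated with catalytic KOtBu in tert-butanol to give 24.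

Step 1. The catalyst may discriminate poorly between the enantiotopic faces of the ketal-flanked dienone, or a second malonate may add to the monoadduct. The fallback sets out from 1 and 2 and comes back at 5. NaOMe (catalytic) in MeOH gives the racemic adduct F2, Krapcho dealkoxycarbonylation gives the racemic monoester F3, and Luche reduction gives the racemic cis alcohol F4. Esterification with (R)-O-methylmandelic acid (DCC, DMAP, CH2Cl2) gives the mandelate of the (1S,3S) alcohol F5 and the mandelate of its enantiomer F6, which are separated by chromatography or crystallisation. Methanolysis of F5 (K2CO3, MeOH, 0 °C) returns 5.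

Step 7. The vinyl ketone 9 may polymerise, or 7 may lose its formyl group, faster than the Michael addition takes place. The fallback sets out from 7 and 8 (step 6 is then not needed) and comes back at 11; it forms the two ring-A bonds in the opposite order. Knoevenagel condensation of the formyl carbon of 7 with the active methylene of 8 (piperidinium acetate, benzene, 25 °C) gives the alkylidene β-keto ester F7. DBU in THF then induces loss of methanol from the β-methoxy ketone, and the C10 carbanion closes ring A onto the vinyl ketone so formed by intramolecular 6-endo-trig Michael addition, again on the face anti to C8, giving 11.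

**Further compounds**

F1 | step 15 | trimethylsilyl enol ether of 21 on the methyl side | C=C(O[Si](C)(C)C)[C@H]1CC2=C(C(=O)OC)[C@H]3[C@](CC=C[C@@]3(C)C(=O)OC)(C(=O)O[C@H]1C4)[C@@H]24
F2 | step 1 | racemic dimethyl 2-(6,6-dimethoxy-3-oxocyclohex-4-en-1-yl)propanedioate | COC(=O)C(C(=O)OC)C1CC(=O)C=CC1(OC)OC
F3 | step 1 | racemic methyl 2-(6,6-dimethoxy-3-oxocyclohex-4-en-1-yl)acetate | COC(=O)CC1CC(=O)C=CC1(OC)OC
F4 | step 1 | racemic cis methyl 2-(3-hydroxy-6,6-dimethoxycyclohex-4-en-1-yl)acetate | COC(=O)C[C@@H]1C[C@H](O)C=CC1(OC)OC.COC(=O)C[C@H]1C[C@@H](O)C=CC1(OC)OC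
F5 | step 1 | (R)-O-methylmandelate of 5 | COC(=O)C[C@@H]1C[C@H](OC(=O)[C@H](OC)c2ccccc2)C=CC1(OC)OC
F6 | step 1 | (R)-O-methylmandelate of the enantiomer of 5 | COC(=O)C[C@H]1C[C@@H](OC(=O)[C@H](OC)c2ccccc2)C=CC1(OC)OC
F7 | step 7 | Knoevenagel adduct of 7 and 8 (alkylidene β-keto ester, C10–H) | COCCC(=O)C(C(=O)OC)=CC1[C@@H]2C[C@H](OC1=O)C=CC2(OC)OC
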